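## Structural features

The target consists of two identical 2,2-dimethylchroman units, each built on a phloroglucinol nucleus whose three oxygens are O1 (in the pyran ring), the C5 hydroxyl and the C7 hydroxyl. Both benzene rings are fully substituted and are joined through C6 and C6' to C1 of a 6-methylheptane chain, so that one sp3 methine carries two aryl groups and a 5-methylhexyl group. C8 of each ring carries an isobutyryl group that is hydrogen-bonded to the C7 hydroxyl. There is no stereocentre (the methine bears two identical aryl groups, C2 bears two methyl groups), so no stereocentres stand next to each other; only slow rotation about the crowded aryl–methine bonds is to be expected. The fragile part is the doubly benzylic bridge between two electron-rich rings: as a free polyphenol it is prone to acid-induced retro-Friedel–Crafts cleavage, to cyclodehydration to a xanthene and to air oxidation. The real difficulty is regiochemical: on each ring the pyran must be fused with O1 next to the acylated C8 and C4 next to the C5 hydroxyl, the bridge must sit between C5 and C7, and every operation must succeed twice in one molecule. The key step exploits the fact that C8a (bearing O1) and C4a (bearing C4) are adjacent ring carbons, flanked by the C5 oxygen on one side and by C8–H on the other. This is the pattern that a 3-alkoxyaryne C4a≡C8a delivers when it takes up the C=O group of an enal, so both substituents and the whole pyran ring arrive in one operation on each ring.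

## Logic of the disconnections

**20 to 19.** The last operation is a global hydrogenation: the two C3–C4 single bonds are traced back to C3=C4 double bonds and the four phenolic O–H bonds to O–benzyl bonds. Cutting here lets the acid- and air-sensitive free polyphenol appear only in the final step, when both rings are already deactivated by their acyl groups. One operation removes two alkenes and four protecting groups. The demand is that the aryl ketones and the aryl–methine bonds survive hydrogen over palladium.

**19 to 16 and 17.** The two C8–C(=O) bonds are cut. In 16, C8–H is the only ring hydrogen and lies between O1 and the C7 ether oxygen, so the acyl groups can be brought in by directed lithiation and acylation with 17. This avoids a Lewis-acid acylation of the bridged free polyphenol, whose doubly benzylic bridge would be at risk of scission. The gain is a bis-chromene free of carbonyl groups. The demand is that ring metalation outruns metalation of the benzylic OCH2 groups, takes place on both rings, and that the hindered ketone formed does not take up a second aryl group.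

**16 to 11 and 12.** On each ring the C4a–C4, C8a–O1 and O1–C2 bonds are cut (six bonds, two rings). Both pyran rings disappear and a bis(o-silylaryl triflate) with the oxygenation of a phloroglucinol remains. The oxygen para to the bridge becomes the leaving group and O1 is supplied by 12. The demand is regioselective addition to an unsymmetrical aryne, twice, and spectator groups that are inert to fluoride and to arynes; benzyl ethers meet this and fall off in the last step.

**11 to 10 to 9.** The two O–S bonds are cut and the phenols are traced back to carbamates. A carbamate on the para oxygen is both the director for introducing silicon at the neighbouring carbon and the precursor of the triflate. An N,N-diethylcarbamate is preferred to an N-monoalkyl one: it has no N–H and cannot fragment to an isocyanate under the basic benzylation of step 4. The price is one extra step, since cleavage and triflation are separate. The demand is a cleavage without acid, which would protodesilylate the electron-rich arylsilane; hydride reduction answers it.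

**9 to 7.** The two aryl–Si bonds are cut. Both positions ortho to the carbamate are equivalent on each ring and each lies between the carbamate and a benzyloxy group, so no regiochemical choice exists. The demand is that lithiation at low temperature beats benzylic deprotonation and the anionic Fries shift.

**7 to 6 to 5.** The four O–benzyl bonds and then the two O–carbamoyl bonds are cut. On each ring the para oxygen (future leaving group) must be told apart from the two ortho oxygens (future C5 and C7 hydroxyls). The para hydroxyl is the only one not flanked by the branched bridge, so carbamoylation comes first and benzylation second. The demand is steric site selectivity among six hydroxyls; this is the weakest point of the early stage.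

**5 to 2 and 3; 2 to 1.** The two aryl–C1 bonds at the methine are cut. Because 3 is threefold symmetric, every ring position is flanked by two hydroxyls and para to the third, so the substitution pattern of 5 follows without a regiochemical choice. The demand is to stop at the 2:1 stage and to avoid xanthene formation (excess 3, mild acid, low temperature). 2 comes from 1 by oxidation of the primary alcohol.

## Other disconnections considered

Alternative 1: The cut is the C7–C8 bond of each benzene ring, so that the aromatic rings are made late from polyketide-type chains.
- **Forward key step:** Mg(OMe)2 in methanol would open both lactones of the bridged bis-pyranone A1 to the bis(3,5,7-triketo methyl ester) A2. In each half of A2 the methylene next to the isobutyryl ketone (future C8) would attack the ester carbon (future C7) in a Claisen condensation, and enolisation would give the bridged bis(phlorisobutyrophenone) A3.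
- **In favour:** Acyl group and bridge are in place before the ring exists. A1 should assemble cleanly from 2, because each of its pyranone rings offers a single nucleophilic carbon, so the oligomers and xanthenes that threaten step 2 are not expected. No protecting groups are needed. On these three points this plan is better than the chosen one.
- **Against:** The chain of A2 can also fold by aldol closure onto the isobutyryl ketone. More seriously, A3 still lacks both pyran rings. Its only free ring carbon (C4a) lies between two hydroxyls, and after C-prenylation the unchelated C5 hydroxyl is the more likely one to close, which would give the wrong fusion.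
- **Comparison:** On structure, A3 holds rings, bridge and acyl groups but leaves the pyran regiochemistry open, which the aryne step settles by construction. On mechanism, a thermodynamically driven ionic condensation is more robust than a reactive-intermediate cascade. On step economy, it is probably equal or shorter up to A3, but at least two further steps of uncertain regiochemistry follow.

Alternative 2: The cut is the C5–C6 bond of each benzene ring, with the pyran rings already present and the bridge methine as the central carbon of a 3-alkylglutarate-derived core.
- **Forward key step:** Excess KN(SiMe3)2 would doubly deprotonate each δ-keto ester arm of A4. The carbanion next to the bridge carbon (future C6) would attack the ester carbon on the dihydropyran (future C5), methoxide would leave, and tautomerisation would give the bis-chroman tetraphenol A5.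
- **In favour:** The position of the pyran oxygen relative to the bridge is fixed by connectivity, so there is no regiochemical question on an arene and no aryne. The bis-arylation of step 2 and all protecting groups are avoided. These are points on which it is better than the chosen plan.
- **Against:** The two ketones of A4 are 1,5-related through the bridge carbon, so an intramolecular aldol closure to a six-membered enone should compete. The required nucleophile is the less acidic, hindered site, and the β-alkoxyacrylate ester is a poor electrophile. A4 itself needs a long synthesis. A5 would still have to be acylated at C8 as a free, acid-labile polyphenol.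
- **Comparison:** Both plans are two-directional and close two rings (equal). This step forms two skeletal bonds against six. The way to A4 is probably longer than steps 1 to 7, and the end-game is weaker.

Alternative 3: The cut is the C8–C(=O) bond on each ring, made last by acyl migration from oxygen.
- **Forward key step:** A5 would be peracylated to the tetraisobutyrate A6. Irradiation at 254 nm would cleave aryl ester O–C(=O) bonds, and the caged acyl radical would recombine at C8, the only unsubstituted ring carbon, to give the diester A7, which needs hydrolysis to 20.
- **In favour:** It is a neutral, reagent-free C–C bond formation that avoids both a Lewis acid and the organolithium of step 9 (better in mildness). The regiochemistry is unambiguous (equal to step 9).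
- **Against:** Photo-Fries reactions tend to stall because the o-hydroxyaryl ketone product absorbs the same light. Radicals that escape the cage give phenols. The doubly benzylic methine C–H is a likely hydrogen donor, which would lead to degradation of the bridge. The reaction must succeed on both rings, and an ester hydrolysis on a base-sensitive polyphenol follows. It presupposes A5 and says nothing about how the rings are made.
- **Comparison:** On structure it addresses only the last two bonds. On mechanism it is a radical-pair process against a polar one. On step economy it needs three operations from A5 against two from 16 in the chosen plan.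

Key step: step 8

Remark: the target has no stereocentre, so SMILES carry no stereodescriptors except the transient alkene geometry of 15; the transient carbinol 4 and benzoxete 14 are stereoisomer mixtures of no consequence.

## Route

Step 1
Reactants: 1 6-methylheptan-1-ol
Product: 2 6-methylheptanal
Conditions: TEMPO (10 mol%), PhI(OAc)2 (1.1 equiv), CH2Cl2, rt
Reagents that add atoms: none
Why: Nitroxyl-catalysed oxidation with PhI(OAc)2 as terminal oxidant takes a primary alcohol to the aldehyde without over-oxidation; the saturated chain has no other reactive site.

Step 2
Reactants: 2 6-methylheptanal; 3 phloroglucinol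
Product: 5 2,2'-(6-methylheptane-1,1-diyl)bis(benzene-1,3,5-triol), via carbinol mono-adduct 4 (not isolated)
Conditions: 3 (8 equiv), HCl (cat.), MeOH–H2O, 0 °C to rt, argon, slow addition of 2
Reagents that add atoms: none
Why: Acid-catalysed hydroxyalkylation of the very nucleophilic arene 3 (Baeyer-type condensation, twofold Friedel–Crafts alkylation) gives carbinol 4, which ionises to a benzylic cation/o-quinone methide and is captured by a second molecule of 3; all ring positions of 3 are equivalent, so no regiochemistry arises. The large excess of 3 should hold back oligomers and the low temperature should hold back cyclodehydration to a xanthene.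

Step 3
Reactants: 5 2,2'-(6-methylheptane-1,1-diyl)bis(benzene-1,3,5-triol)
Product: 6 4,4'-(6-methylheptane-1,1-diyl)bis(3,5-dihydroxyphenyl) bis(N,N-diethylcarbamate)
Conditions: Et2NCOCl (2.1 equiv), Et3N, DMAP (cat.), MeCN, 0 to 40 °C
Reagents that add atoms: N,N-diethylcarbamoyl chloride, CCN(CC)C(=O)Cl
Why: O-Carbamoylation through the bulky N-carbamoylpyridinium ion should pick the two para hydroxyls, the only ones not flanked by the branched bridge and not tied up in inter-ring hydrogen bonds. The N,N-dialkylcarbamate has no N–H, so it cannot fragment to an isocyanate in the basic step 4, and it is a strong director for step 5.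

Step 4
Reactants: 6 4,4'-(6-methylheptane-1,1-diyl)bis(3,5-dihydroxyphenyl) bis(N,N-diethylcarbamate)
Product: 7 4,4'-(6-methylheptane-1,1-diyl)bis[3,5-bis(benzyloxy)phenyl] bis(N,N-diethylcarbamate)
Conditions: BnBr (5 equiv), K2CO3, Bu4NI (cat.), DMF, 50 °C
Reagents that add atoms: benzyl bromide, BrCc1ccccc1
Why: Williamson etherification of the four remaining phenols; with only two free oxygens per ring the phenoxides behave as resorcinol-type O-nucleophiles, and the N,N-diethylcarbamates are inert to K2CO3.

Step 5
Reactants: 7 4,4'-(6-methylheptane-1,1-diyl)bis[3,5-bis(benzyloxy)phenyl] bis(N,N-diethylcarbamate)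
Product: 9 4,4'-(6-methylheptane-1,1-diyl)bis[3,5-bis(benzyloxy)-2-(trimethylsilyl)phenyl] bis(N,N-diethylcarbamate), via dilithio species 8 (not isolated)
Conditions: s-BuLi (2.5 equiv), TMEDA, THF, −78 °C; then Me3SiCl, −78 °C to rt
Reagents that add atoms: chlorotrimethylsilane, C[Si](C)(C)Cl
Why: Directed ortho-metalation (Snieckus type): on each ring the two positions ortho to the carbamate are equivalent and lie between the carbamate and a benzyloxy group, so cooperative direction should give one dilithio species 8 at −78 °C, below the temperature of the anionic ortho-Fries shift. Silylation of 8 then gives 9.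

Step 6
Reactants: 9 4,4'-(6-methylheptane-1,1-diyl)bis[3,5-bis(benzyloxy)-2-(trimethylsilyl)phenyl] bis(N,N-diethylcarbamate)
Product: 10 4,4'-(6-methylheptane-1,1-diyl)bis[3,5-bis(benzyloxy)-2-(trimethylsilyl)phenol]
Conditions: LiAlH4, THF, 0 to 50 °C; H2O, aq. NaOH work-up
Reagents that add atoms: none
Why: Hydride reduction cleaves aryl N,N-dialkylcarbamates to the phenols, the carbamoyl carbon leaving as the N-methylamine. Benzyl ethers and aryl–silicon bonds are inert to LiAlH4, and acid, which would protodesilylate the electron-rich arylsilane, is avoided.

Step 7
Reactants: 10 4,4'-(6-methylheptane-1,1-diyl)bis[3,5-bis(benzyloxy)-2-(trimethylsilyl)phenol]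
Product: 11 4,4'-(6-methylheptane-1,1-diyl)bis[3,5-bis(benzyloxy)-2-(trimethylsilyl)phenyl] bis(trifluoromethanesulfonate)
Conditions: Tf2O (2.4 equiv), pyridine, CH2Cl2, −20 to 0 °C
Reagents that add atoms: trifluoromethanesulfonic anhydride, O=S(=O)(OS(=O)(=O)C(F)(F)F)C(F)(F)F
Why: O-Sulfonylation of the two phenols, the standard last step towards o-silylaryl triflates; pyridine buffers the triflic acid so that the arylsilane is not protodesilylated.

Step 8
Reactants: 11 4,4'-(6-methylheptane-1,1-diyl)bis[3,5-bis(benzyloxy)-2-(trimethylsilyl)phenyl] bis(trifluoromethanesulfonate); 12 3-methylbut-2-enal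
Product: 16 1,1-bis(5,7-dibenzyloxy-2,2-dimethyl-2H-chromen-6-yl)-6-methylheptane, via bis-aryne 13 (not isolated), via bis-benzoxete 14 (not isolated), via bis(o-quinone methide) 15 (not isolated)
Conditions: CsF (6 equiv), 12 (10 equiv), MeCN (high dilution), rt to 40 °C
Reagents that add atoms: none
Why: Fluoride attacks each silicon and the aryl anion expels the neighbouring triflate, so that bis-aryne 13 (C4a≡C8a on each ring) is released slowly from sparingly soluble CsF. The carbonyl oxygen of 12 adds to C8a and the aryl anion at C4a closes on the carbonyl carbon, a formal [2+2] cycloaddition that gives benzoxete 14 with the C8a–O1 and C4a–C4 bonds. 4π-Electrocyclic opening gives the o-quinone methide 15, a 1-oxatriene, and thermal disrotatory oxa-6π electrocyclisation onto the dimethylvinyl terminus forms O1–C2 and closes each six-membered pyran ring. The closest known reaction type is the fluoride-induced annulation of o-silylaryl triflates with α,β-unsaturated aldehydes to 2H-chromenes, here run in two directions on independent rings. No stereocentre is created, since the benzoxete carbon of 14 becomes sp2 in 15 and C2 carries two methyl groups. The regioselectivity needed, oxygen to C8a, is secured by the C5 benzyloxy group, whose inductive pull makes the distal carbon C8a the electrophilic aryne terminus and stabilises the anion at C4a; C8a is also the less hindered carbon, next to C8–H. The geometry of 15 needed for ring closure is favoured because the dienyl arm would clash with the C5 benzyloxy group in the other geometry. Excess 12 and high dilution should hold back aryne self-reactions, capture of 15 by a second aryne and ene reactions of the product.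

Step 9
Reactants: 16 1,1-bis(5,7-dibenzyloxy-2,2-dimethyl-2H-chromen-6-yl)-6-methylheptane; 17 isobutyric anhydride
Product: 19 1,1-bis(5,7-dibenzyloxy-8-isobutyryl-2,2-dimethyl-2H-chromen-6-yl)-6-methylheptane, via dilithio species 18 (not isolated)
Conditions: n-BuLi (2.6 equiv), THF, 0 °C; then cannulated into 17 (6 equiv), THF, −78 °C to rt; aq. NH4Cl
Reagents that add atoms: none
Why: Alkoxy-directed ortho-lithiation: C8–H is the only ring hydrogen and lies between O1 and the C7 benzyloxy oxygen, the same doubly activated situation as C2 of a 1,3-dialkoxybenzene. Inverse addition of the aryllithium 18 to excess anhydride 17 at −78 °C acylates each ring (ketone synthesis from an organolithium and a carboxylic anhydride), each anhydride molecule passing on one acyl group and releasing the other as lithium isobutyrate, and the resulting aryl isopropyl ketone, flanked by two ortho oxygens, is too hindered for a second addition. The acyl groups are thus placed without Lewis acid.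

Step 10
Reactants: 19 1,1-bis(5,7-dibenzyloxy-8-isobutyryl-2,2-dimethyl-2H-chromen-6-yl)-6-methylheptane
Product: 20 1,1-bis(5,7-dihydroxy-8-isobutyryl-2,2-dimethylchroman-6-yl)-6-methylheptane
Conditions: H2 (1 atm), Pd/C (10%), EtOAc–EtOH, rt
Reagents that add atoms: none
Why: Heterogeneous hydrogenation saturates the two styrene-type C3=C4 bonds and hydrogenolyses the four benzyl ethers in one operation. The hindered aryl ketones, hydrogen-bonded to the C7 hydroxyls once these are freed, should not be reduced under neutral conditions at 1 atm.

## Compound list

1 | 6-methylheptan-1-ol | CC(C)CCCCCO | starting material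
2 | 6-methylheptanal | CC(C)CCCCC=O | intermediate
3 | phloroglucinol (benzene-1,3,5-triol) | Oc1cc(O)cc(O)c1 | starting material
4 | 2-(1-hydroxy-6-methylheptyl)benzene-1,3,5-triol (racemic carbinol mono-adduct, not isolated) | CC(C)CCCCC(O)c1c(O)cc(O)cc1O | intermediate
5 | 2,2'-(6-methylheptane-1,1-diyl)bis(benzene-1,3,5-triol) (bridged hexaol) | CC(C)CCCCC(c1c(O)cc(O)cc1O)c1c(O)cc(O)cc1O | intermediate
6 | 4,4'-(6-methylheptane-1,1-diyl)bis(3,5-dihydroxyphenyl) bis(N,N-diethylcarbamate) | CC(C)CCCCC(c1c(O)cc(OC(=O)N(CC)CC)cc1O)c1c(O)cc(OC(=O)N(CC)CC)cc1O | intermediate
7 | 4,4'-(6-methylheptane-1,1-diyl)bis[3,5-bis(benzyloxy)phenyl] bis(N,N-diethylcarbamate) | CC(C)CCCCC(c1c(OCc2ccccc2)cc(OC(=O)N(CC)CC)cc1OCc1ccccc1)c1c(OCc2ccccc2)cc(OC(=O)N(CC)CC)cc1OCc1ccccc1 | intermediate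
8 | dilithio species of 7, lithium on the ring carbon between carbamate and benzyloxy group of each ring (not isolated) | CC(C)CCCCC(c1c(OCc2ccccc2)cc(OC(=O)N(CC)CC)c([Li])c1OCc1ccccc1)c1c(OCc2ccccc2)cc(OC(=O)N(CC)CC)c([Li])c1OCc1ccccc1 | intermediate
9 | 4,4'-(6-methylheptane-1,1-diyl)bis[3,5-bis(benzyloxy)-2-(trimethylsilyl)phenyl] bis(N,N-diethylcarbamate) | CC(C)CCCCC(c1c(OCc2ccccc2)cc(OC(=O)N(CC)CC)c([Si](C)(C)C)c1OCc1ccccc1)c1c(OCc2ccccc2)cc(OC(=O)N(CC)CC)c([Si](C)(C)C)c1OCc1ccccc1 | intermediate
10 | 4,4'-(6-methylheptane-1,1-diyl)bis[3,5-bis(benzyloxy)-2-(trimethylsilyl)phenol] | CC(C)CCCCC(c1c(OCc2ccccc2)cc(O)c([Si](C)(C)C)c1OCc1ccccc1)c1c(OCc2ccccc2)cc(O)c([Si](C)(C)C)c1OCc1ccccc1 | intermediate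
11 | 4,4'-(6-methylheptane-1,1-diyl)bis[3,5-bis(benzyloxy)-2-(trimethylsilyl)phenyl] bis(trifluoromethanesulfonate) | CC(C)CCCCC(c1c(OCc2ccccc2)cc(OS(=O)(=O)C(F)(F)F)c([Si](C)(C)C)c1OCc1ccccc1)c1c(OCc2ccccc2)cc(OS(=O)(=O)C(F)(F)F)c([Si](C)(C)C)c1OCc1ccccc1 | intermediate
12 | 3-methylbut-2-enal | CC(C)=CC=O | starting material
13 | 1,1-bis(2,6-dibenzyloxy-3,4-didehydrophenyl)-6-methylheptane (bis-aryne, not isolated) | CC(C)CCCCC(C1=C(OCc2ccccc2)C#CC=C1OCc1ccccc1)C1=C(OCc2ccccc2)C#CC=C1OCc1ccccc1 | intermediate
14 | bis(2H-benzoxete): on each ring the oxete oxygen on C8a and the CH(CH=CMe2) carbon on C4a (stereoisomer mixture, not isolated) | CC(C)CCCCC(c1c(OCc2ccccc2)cc2OC(C=C(C)C)c2c1OCc1ccccc1)c1c(OCc2ccccc2)cc2OC(C=C(C)C)c2c1OCc1ccccc1 | intermediate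
15 | bis(o-quinone methide): on each ring C8a is a carbonyl and C4a carries the exocyclic 3-methylbut-2-enylidene group, dienyl arm on the carbonyl side (not isolated) | CC(C)CCCCC(C1=C(OCc2ccccc2)/C(=C/C=C(C)C)C(=O)C=C1OCc1ccccc1)C1=C(OCc2ccccc2)/C(=C/C=C(C)C)C(=O)C=C1OCc1ccccc1 | intermediate
16 | 1,1-bis(5,7-dibenzyloxy-2,2-dimethyl-2H-chromen-6-yl)-6-methylheptane | CC(C)CCCCC(c1c(OCc2ccccc2)cc3OC(C)(C)C=Cc3c1OCc1ccccc1)c1c(OCc2ccccc2)cc3OC(C)(C)C=Cc3c1OCc1ccccc1 | intermediate
17 | isobutyric anhydride (2-methylpropanoic anhydride) | CC(C)C(=O)OC(=O)C(C)C | starting material
18 | 8,8'-dilithio species of 16 (not isolated) | CC(C)CCCCC(c1c(OCc2ccccc2)c([Li])c3OC(C)(C)C=Cc3c1OCc1ccccc1)c1c(OCc2ccccc2)c([Li])c3OC(C)(C)C=Cc3c1OCc1ccccc1 | intermediate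
19 | 1,1-bis(5,7-dibenzyloxy-8-isobutyryl-2,2-dimethyl-2H-chromen-6-yl)-6-methylheptane | CC(C)CCCCC(c1c(OCc2ccccc2)c(C(=O)C(C)C)c3OC(C)(C)C=Cc3c1OCc1ccccc1)c1c(OCc2ccccc2)c(C(=O)C(C)C)c3OC(C)(C)C=Cc3c1OCc1ccccc1 | intermediate
20 | 1,1-bis(5,7-dihydroxy-8-isobutyryl-2,2-dimethylchroman-6-yl)-6-methylheptane (CNP0275635.0) | CC(C)CCCCC(c1c(O)c2c(c(C(=O)C(C)C)c1O)OC(C)(C)CC2)c1c(O)c2c(c(C(=O)C(C)C)c1O)OC(C)(C)CC2 | target

## Step count and least certain steps

Total: 10 steps. Longest linear sequence: 10 steps (1 to 20; compounds 3, 12 and 17 enter as purchased partners).

**Key step (step 8).** The likely failure is incomplete twofold annulation together with self-consumption of the arynes (dimerisation, addition of fluoride or of deprotonated acetonitrile, capture of the quinone methide by a second aryne), because two short-lived arynes in one molecule must each find an aldehyde. Erosion of the regiochemistry on one ring would also give inseparable isomers.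

The fallback avoids arynes altogether. It sets out from 7, whose carbamates would be reduced off with LiAlH4 to give 1,1-bis(2,6-dibenzyloxy-4-hydroxyphenyl)-6-methylheptane F1. Condensation of F1 with 12 under ethylenediammonium diacetate catalysis in hot toluene (the classical phenol–enal chromene annulation) should then give 16, where it rejoins the route. This annulation proceeds by C-alkylation at the carbon ortho to the free hydroxyl, dehydration to an o-quinone methide and oxa-6π closure. Both ortho positions of each phenol are equivalent, so only one product is possible.

**Para-selective carbamoylation (step 3).** The likely failure is insufficient site discrimination among six hydroxyls, with carbamoylation of ortho hydroxyls and over-carbamoylation, since the selectivity rests on steric and hydrogen-bonding differences alone. Step 2 before it carries the related danger of over-condensation.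

The fallback builds the differentiation into the monomer and bypasses steps 2 to 4; it sets out from 2 and rejoins the route at 7. Commercial 3,5-dibenzyloxyphenol would be silylated (i-Pr3SiCl, imidazole) to (3,5-dibenzyloxyphenoxy)triisopropylsilane F2. n-BuLi in THF at 0 °C should lithiate F2 between the two benzyloxy groups, since the bulky silyloxy group neither directs nor admits metalation next to it, and addition to 2 would give 1-[2,6-bis(benzyloxy)-4-(triisopropylsilyloxy)phenyl]-6-methylheptan-1-ol F3. Ionisation of F3 with catalytic Sc(OTf)3 in the presence of a second equivalent of F2 should give Friedel–Crafts alkylation para to the silyloxy group, the position farthest from the bulky silyl group, to give 1,1-bis[2,6-bis(benzyloxy)-4-(triisopropylsilyloxy)phenyl]-6-methylheptane F4. Desilylation with Bu4NF would give 1,1-bis(2,6-dibenzyloxy-4-hydroxyphenyl)-6-methylheptane F1, and carbamoylation (NaH, Et2NCOCl) would give 7.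

**Twofold ortho-silylation (step 5).** The likely failure is competing deprotonation at the benzylic OCH2 groups and incomplete lithiation of the second ring, which would leave mono-silylated material; warming before the quench would start the anionic Fries shift.

The fallback replaces deprotonation by halogen–metal exchange. It sets out from 7, which would be brominated once on each ring with N-bromosuccinimide in MeCN at 0 °C in the dark (ortho to the carbamate, para to a benzyloxy group; both such positions are equivalent). This gives 4,4'-(6-methylheptane-1,1-diyl)bis[3,5-bis(benzyloxy)-2-bromophenyl] bis(N,N-diethylcarbamate) F5. Bromine–lithium exchange with n-BuLi at −78 °C, which is faster than any deprotonation, would give the same dilithio species 8, and Me3SiCl would give 9, where the route is rejoined.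

**C8 acylation (step 9).** The likely failure is metalation of benzylic OCH2 groups followed by Wittig-type rearrangement, and proton transfer from the α-C–H of the anhydride or of the ketone already formed to the hindered aryllithium, which would return unacylated rings and stop at mono-acylation.

The fallback reverses the order of the end-game. It sets out from 16, which would be hydrogenated (H2, Pd/C) to 1,1-bis(5,7-dihydroxy-2,2-dimethylchroman-6-yl)-6-methylheptane F6. Friedel–Crafts acylation of F6 at C8, the only free ring position, with isobutyryl chloride and AlCl3 in CH2Cl2–MeNO2 at 0 °C would give 20 directly. The cost is exposure of the acid-labile bridge to a Lewis acid, which is why this order is held in reserve.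

## Further compounds

F1 | step 8 | 1,1-bis(2,6-dibenzyloxy-4-hydroxyphenyl)-6-methylheptane | CC(C)CCCCC(c1c(OCc2ccccc2)cc(O)cc1OCc1ccccc1)c1c(OCc2ccccc2)cc(O)cc1OCc1ccccc1
F2 | step 3 | (3,5-dibenzyloxyphenoxy)triisopropylsilane | CC(C)[Si](Oc1cc(OCc2ccccc2)cc(OCc2ccccc2)c1)(C(C)C)C(C)C
F3 | step 3 | 1-[2,6-bis(benzyloxy)-4-(triisopropylsilyloxy)phenyl]-6-methylheptan-1-ol (racemic) | CC(C)CCCCC(O)c1c(OCc2ccccc2)cc(O[Si](C(C)C)(C(C)C)C(C)C)cc1OCc1ccccc1
F4 | step 3 | 1,1-bis[2,6-bis(benzyloxy)-4-(triisopropylsilyloxy)phenyl]-6-methylheptane | CC(C)CCCCC(c1c(OCc2ccccc2)cc(O[Si](C(C)C)(C(C)C)C(C)C)cc1OCc1ccccc1)c1c(OCc2ccccc2)cc(O[Si](C(C)C)(C(C)C)C(C)C)cc1OCc1ccccc1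
F5 | step 5 | 4,4'-(6-methylheptane-1,1-diyl)bis[3,5-bis(benzyloxy)-2-bromophenyl] bis(N,N-diethylcarbamate) | CC(C)CCCCC(c1c(OCc2ccccc2)cc(OC(=O)N(CC)CC)c(Br)c1OCc1ccccc1)c1c(OCc2ccccc2)cc(OC(=O)N(CC)CC)c(Br)c1OCc1ccccc1
F6 | step 9 | 1,1-bis(5,7-dihydroxy-2,2-dimethylchroman-6-yl)-6-methylheptane | CC(C)CCCCC(c1c(O)c2CCC(C)(C)Oc2cc1O)c1c(O)c2CCC(C)(C)Oc2cc1O
A1 | alternative 1 | 3,3'-(6-methylheptane-1,1-diyl)bis[4-hydroxy-6-(3-methyl-2-oxobutyl)-2H-pyran-2-one] | CC(C)CCCCC(C1=C(O)C=C(CC(=O)C(C)C)OC1=O)C1=C(O)C=C(CC(=O)C(C)C)OC1=O
A2 | alternative 1 | dimethyl 2,2'-(6-methylheptane-1,1-diyl)bis(8-methyl-3,5,7-trioxononanoate) (keto form, stereoisomer mixture) | CC(C)CCCCC(C(C(=O)OC)C(=O)CC(=O)CC(=O)C(C)C)C(C(=O)OC)C(=O)CC(=O)CC(=O)C(C)C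
A3 | alternative 1 | 6-methylheptylidene-bridged bis(phlorisobutyrophenone) | CC(C)CCCCC(c1c(O)cc(O)c(C(=O)C(C)C)c1O)c1c(O)cc(O)c(C(=O)C(C)C)c1O
A4 | alternative 2 | dimethyl 6,6'-[4-(5-methylhexyl)-2,6-dioxoheptane-1,7-diyl]bis(2,2-dimethyl-3,4-dihydro-2H-pyran-5-carboxylate) | CC(C)CCCCC(CC(=O)CC1=C(C(=O)OC)CCC(C)(C)O1)CC(=O)CC1=C(C(=O)OC)CCC(C)(C)O1
A5 | alternative 2 | 1,1-bis(5,7-dihydroxy-2,2-dimethylchroman-6-yl)-6-methylheptane | CC(C)CCCCC(c1c(O)c2CCC(C)(C)Oc2cc1O)c1c(O)c2CCC(C)(C)Oc2cc1O
A6 | alternative 3 | 5,5',7,7'-tetra-O-isobutyrate of 1,1-bis(5,7-dihydroxy-2,2-dimethylchroman-6-yl)-6-methylheptane | CC(C)CCCCC(c1c(OC(=O)C(C)C)c2CCC(C)(C)Oc2cc1OC(=O)C(C)C)c1c(OC(=O)C(C)C)c2CCC(C)(C)Oc2cc1OC(=O)C(C)C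
A7 | alternative 3 | 5,5'-di-O-isobutyrate of the target | CC(C)CCCCC(c1c(OC(=O)C(C)C)c2CCC(C)(C)Oc2c(C(=O)C(C)C)c1O)c1c(OC(=O)C(C)C)c2CCC(C)(C)Oc2c(C(=O)C(C)C)c1O
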